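Labdane numbering is used: ring A = C1–C5 and C10, ring B = C5–C10, C11 on C9, C17 the formyl carbon on C8. Ring B holds a Diels–Alder retron: oxygen at C8 beside C9 bearing carbon C11, and the methylated ring-fusion carbon C10. An acyclic (E)-1-silyloxydiene (C5–C8) and an (E)-β-methyl enal (C9=C10, C11 formyl), tethered by C1–C4, undergo an intramolecular Diels–Alder reaction that forms the C5–C10 ring-fusion bond and C8–C9, closing both rings at once. The single CBS-derived centre C3 relays to C5, C9 and C10; C8 follows from equatorial addition to the derived ketone.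

Key step: step 8

Remarks: (a) the target is read as 3R,5S,8R,9S,10R with a 13Z side chain; the SMILES strings carry the configuration of every compound. (b) Bromide 3 is taken as the geometrically pure E isomer.

**Step 1**
Reactants: 1 2,2-dimethylpent-4-enoic acid
Product: 2 3,3-dimethylhex-5-en-2-one
Conditions: MeLi (2.2 equiv), Et2O, 0 °C to rt; inverse quench into cold 1 M HCl
Reagents that add atoms: methyllithium, [Li]C
Why: Organolithium addition to a lithium carboxylate (ketone synthesis from a carboxylic acid) stops at the dilithium gem-diolate, which gives the methyl ketone only on quench, and the α-quaternary centre precludes enolisation.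

**Step 2**
Reactants: 2 3,3-dimethylhex-5-en-2-one; 3 methyl (2E)-4-bromo-3-methylbut-2-enoate
Product: 5 methyl (2E)-3,7,7-trimethyl-6-oxodeca-2,9-dienoate, via lithium enolate 4 (not isolated)
Conditions: LiN(iPr)2 (1.25 equiv), 2 (1.3 equiv), THF, −78 °C; then 3 (limiting), DMPU, −78 to −20 °C
Reagents that add atoms: none
Why: Kinetic enolate alkylation (SN2 on an allylic bromide) is regiochemically unambiguous because the methyl group is the only enolisable position, and the E enoate geometry is carried in unchanged from 3.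

**Step 3**
Reactants: 5 methyl (2E)-3,7,7-trimethyl-6-oxodeca-2,9-dienoate
Product: 6 methyl (2E,6R)-6-hydroxy-3,7,7-trimethyldeca-2,9-dienoate
Conditions: (S)-2-methyl-CBS-oxazaborolidine (0.2 equiv), catecholborane (1.8 equiv), PhMe, −40 °C; MeOH, then aq. NaOH work-up
Reagents that add atoms: none
Why: Corey–Bakshi–Shibata reduction, in which the tertiary alkyl group acts as the large and the CH2 chain as the small substituent so that the (S)-catalyst sets the 6R carbinol (future C3), while catecholborane leaves enoate and terminal alkene untouched.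

**Step 4**
Reactants: 6 methyl (2E,6R)-6-hydroxy-3,7,7-trimethyldeca-2,9-dienoate
Product: 7 methyl (2E,6R)-6-(tert-butyldimethylsilyloxy)-3,7,7-trimethyldeca-2,9-dienoate
Conditions: TBSOTf (1.3 equiv), 2,6-lutidine (2.5 equiv), CH2Cl2, −78 to 0 °C
Reagents that add atoms: tert-butyldimethylsilyl trifluoromethanesulfonate, CC(C)(C)[Si](C)(C)OS(=O)(=O)C(F)(F)F
Why: Silylation of a hindered secondary alcohol with a silyl triflate and a non-nucleophilic base, which avoids the alkoxide that could close onto the enoate by oxa-Michael addition.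

**Step 5**
Reactants: 7 methyl (2E,6R)-6-(tert-butyldimethylsilyloxy)-3,7,7-trimethyldeca-2,9-dienoate
Product: 8 methyl (2E,6R,9E)-6-(tert-butyldimethylsilyloxy)-3,7,7-trimethyl-11-oxoundeca-2,9-dienoate
Conditions: crotonaldehyde (5 equiv), second-generation Hoveyda–Grubbs catalyst RuCl2(H2IMes)(=CH-C6H4-2-OiPr) (5 mol %), CH2Cl2, 40 °C
Reagents that add atoms: (E)-but-2-enal (crotonaldehyde), C/C=C/C=O
Why: Olefin cross-metathesis of the unhindered monosubstituted alkene with an enal partner gives the E-enal thermodynamically, and the trisubstituted enoate is inert to the ruthenium carbene.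

**Step 6**
Reactants: 8 methyl (2E,6R,9E)-6-(tert-butyldimethylsilyloxy)-3,7,7-trimethyl-11-oxoundeca-2,9-dienoate
Product: 9 methyl (2E,6R,8E,10E)-6-(tert-butyldimethylsilyloxy)-3,7,7-trimethyl-11-(triethylsilyloxy)undeca-2,8,10-trienoate
Conditions: TESOTf (1.3 equiv), Et3N (2.5 equiv), Et2O, −78 to 0 °C; chromatography on Et3N-deactivated silica
Reagents that add atoms: triethylsilyl trifluoromethanesulfonate, CC[Si](CC)(CC)OS(=O)(=O)C(F)(F)F
Why: Soft enolisation (O-silylation of the enal, then γ-deprotonation at C5 by the amine) gives the 1-silyloxy-1,3-diene, E at both double bonds because of the s-trans enal and the bulky quaternary C4 (any 10Z isomer would be a spectator later), and the ester is not enolised under these conditions.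

**Step 7**
Reactants: 9 methyl (2E,6R,8E,10E)-6-(tert-butyldimethylsilyloxy)-3,7,7-trimethyl-11-(triethylsilyloxy)undeca-2,8,10-trienoate
Product: 10 (2E,6R,8E,10E)-6-(tert-butyldimethylsilyloxy)-3,7,7-trimethyl-11-(triethylsilyloxy)undeca-2,8,10-trien-1-ol
Conditions: iBu2AlH (2.5 equiv), CH2Cl2, −78 °C; aq. KNaC4H4O6 (potassium sodium tartrate) work-up
Reagents that add atoms: none
Why: Aluminium hydride 1,2-reduction of the conjugated ester to the allylic alcohol, with silyl ether and silyl dienol ether inert to hydride and preserved by the neutral tartrate work-up.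

**Step 8**
Reactants: 10 (2E,6R,8E,10E)-6-(tert-butyldimethylsilyloxy)-3,7,7-trimethyl-11-(triethylsilyloxy)undeca-2,8,10-trien-1-ol
Product: 12 trans-fused octalin aldehyde (Diels–Alder adduct), via enal 11 (not isolated)
Conditions: MnO2 (20 equiv), CH2Cl2, rt; filter through Celite, concentrate; PhMe (0.01 M), BHT (5 mol %), silylated sealed tube, 120 °C
Reagents that add atoms: none
Why: MnO2 oxidises the allylic alcohol to (E)-enal 11, which on heating undergoes a concerted but asynchronous normal-electron-demand intramolecular Diels–Alder reaction of a 1,3,9-decatriene (known type: thermal type 1 cyclisation of terminally activated decatrienes with 1-silyloxydienes), the large HOMO coefficient at C5 meeting the enal β-carbon C10 so that the C5–C10 ring-fusion bond leads and C8–C9 follows. Ring B is closed as the cyclohexene of the suprafacial [4+2] event, and ring A is closed by the same C5–C10 bond in the fused mode, its C1–C4 tether folding as a chair. The E enal fixes the C10 methyl and the C9 formyl group cis, the (E)-silyl enol ether terminus fixes the C8 silyloxy group cis to the formyl group, and the endo transition state (formyl and C10 methyl under the diene) fixes H5 anti to the C10 methyl, i.e. the trans ring fusion. The absolute sense comes from C3, whose OTBS group prefers the equatorial site of the chair tether and thereby selects one diene face. The selectivity most needed is endo over exo (trans over cis fusion), which rests on secondary overlap of the formyl group and on the chair tether, while regiochemistry is fixed by the tether and reinforced by the donor (C8 oxygen) and acceptor (C11 formyl) polarity.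

**Step 9**
Reactants: 12 trans-fused octalin aldehyde
Product: 13 trans-decalin aldehyde
Conditions: H2 (1 atm), 10% Pd/C, EtOAc, rt
Reagents that add atoms: none
Why: Heterogeneous catalytic hydrogenation saturates the cis-disubstituted C6=C7 bond without creating a stereocentre, and aldehyde and silyl ethers survive the neutral conditions.

**Step 10**
Reactants: 13 trans-decalin aldehyde
Product: 14 9-vinyl decalin
Conditions: Ph3PCH3Br (2.0 equiv), KOtBu (1.9 equiv), THF, 0 °C; then 13, 0 °C to rt
Reagents that add atoms: methyltriphenylphosphonium bromide, C[P+](c1ccccc1)(c1ccccc1)c1ccccc1.[Br-]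
Why: Wittig methylenation converts the hindered aldehyde into the vinyl group, and C9 is safe because the equatorial formyl group is already the thermodynamic epimer.

**Step 11**
Reactants: 15 but-2-ynoic acid
Product: 16 2-(trimethylsilyl)ethyl but-2-ynoate
Conditions: 2-(trimethylsilyl)ethanol (1.1 equiv), DCC (1.1 equiv), DMAP (5 mol %), CH2Cl2, 0 °C to rt
Reagents that add atoms: 2-(trimethylsilyl)ethanol, C[Si](C)(C)CCO
Why: Steglich esterification installs a 2-(trimethylsilyl)ethyl ester that fluoride will later remove together with the C3 silyl ether.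

**Step 12**
Reactants: 16 2-(trimethylsilyl)ethyl but-2-ynoate
Product: 17 2-(trimethylsilyl)ethyl (2Z)-3-iodobut-2-enoate
Conditions: NaI (1.6 equiv), AcOH, 110 °C
Reagents that add atoms: sodium iodide, [Na+].[I-]
Why: Hydroiodination of a 2-alkynoate (conjugate addition of iodide, then anti protonation) gives the Z-β-iodoenoate with iodine cis to the ester.

**Step 13**
Reactants: 14 9-vinyl decalin; 17 2-(trimethylsilyl)ethyl (2Z)-3-iodobut-2-enoate
Product: 19 2-(trimethylsilyl)ethyl (13Z)-3-(tert-butyldimethylsilyloxy)-8-(triethylsilyloxy)-17-norlabd-13-en-15-oate, via alkylborane 18 (not isolated)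
Conditions: 9-BBN dimer (1.5 equiv B–H), THF, rt to 50 °C; then 17 (1.3 equiv), PdCl2(dppf) (5 mol %), AsPh3 (10 mol %), Cs2CO3 (3 equiv), DMF/H2O, rt
Reagents that add atoms: none
Why: Anti-Markovnikov hydroboration of the vinyl group followed by B-alkyl Suzuki–Miyaura coupling, which proceeds with retention at the iodoalkene, delivers the Z-3-methyl-2-enoate side chain.

**Step 14**
Reactants: 19 2-(trimethylsilyl)ethyl (13Z)-3-(tert-butyldimethylsilyloxy)-8-(triethylsilyloxy)-17-norlabd-13-en-15-oate
Product: 20 2-(trimethylsilyl)ethyl (13Z)-3-(tert-butyldimethylsilyloxy)-8-hydroxy-17-norlabd-13-en-15-oate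
Conditions: PPTS (0.3 equiv), MeOH/CH2Cl2 (1:1), 0 °C to rt
Reagents that add atoms: none
Why: Acid-catalysed methanolysis (selective silyl ether cleavage) removes the triethylsilyl group far faster than the hindered tert-butyldimethylsilyl ether at C3.

**Step 15**
Reactants: 20 2-(trimethylsilyl)ethyl (13Z)-3-(tert-butyldimethylsilyloxy)-8-hydroxy-17-norlabd-13-en-15-oate
Product: 21 2-(trimethylsilyl)ethyl (13Z)-3-(tert-butyldimethylsilyloxy)-8-oxo-17-norlabd-13-en-15-oate
Conditions: Dess–Martin periodinane (1.5 equiv), NaHCO3, CH2Cl2, rt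
Reagents that add atoms: none
Why: Dess–Martin oxidation converts the secondary alcohol into the C8 ketone under buffered, non-epimerising conditions.

**Step 16**
Reactants: 21 2-(trimethylsilyl)ethyl (13Z)-3-(tert-butyldimethylsilyloxy)-8-oxo-17-norlabd-13-en-15-oate
Product: 22 2-(trimethylsilyl)ethyl (13Z)-3-(tert-butyldimethylsilyloxy)-8-hydroxy-17-(propan-2-ylidene)labd-13-en-15-oate
Conditions: CeCl3 (anhydrous, 3 equiv), 2-methylprop-1-enylmagnesium bromide (3 equiv), THF, −78 °C; then 21, −78 to −40 °C; aq. NH4Cl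
Reagents that add atoms: 2-methylprop-1-enylmagnesium bromide, CC(C)=C[Mg]Br
Why: Organocerium (Imamoto) 1,2-addition to the hindered, enolisable ketone occurs along the equatorial trajectory because the axial C10 methyl blocks axial attack, which sets C8 with the hydroxyl axial and cis to the C10 methyl and the alkenyl group equatorial, and the low-temperature cerium reagent spares the ester.

**Step 17**
Reactants: 22 2-(trimethylsilyl)ethyl (13Z)-3-(tert-butyldimethylsilyloxy)-8-hydroxy-17-(propan-2-ylidene)labd-13-en-15-oate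
Product: 23 (13Z)-3,8-dihydroxy-17-(propan-2-ylidene)labd-13-en-15-oic acid
Conditions: Bu4NF (6 equiv), THF, 50 °C; aq. NH4Cl work-up, pH 4
Reagents that add atoms: none
Why: Fluoride-mediated desilylation cleaves the C3 silyl ether and, by β-elimination of ethylene, the 2-(trimethylsilyl)ethyl ester in one operation without harming the tertiary allylic alcohol or the Z-enoate.

**Step 18**
Reactants: 23 (13Z)-3,8-dihydroxy-17-(propan-2-ylidene)labd-13-en-15-oic acid
Product: 25 (13Z)-3,8-dihydroxy-17-oxolabd-13-en-15-oic acid (target), via ozonide 24 (not isolated)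
Conditions: O3 (1.0 equiv by titration, Sudan Red 7B indicator), CH2Cl2/EtOAc, −78 °C; then PPh3 (1.2 equiv), −78 °C to rt
Reagents that add atoms: ozone, [O-][O+]=O
Why: Ozonolysis with reductive work-up cleaves the electron-rich isolated trisubstituted alkene in preference to the acid-conjugated one (titrated ozone, indicator dye) and releases the tertiary α-hydroxy aldehyde under neutral conditions.

**Compound list**

1 | 2,2-dimethylpent-4-enoic acid | C=CCC(C)(C)C(=O)O | starting material
2 | 3,3-dimethylhex-5-en-2-one | CC(=O)C(C)(C)CC=C | intermediate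
3 | methyl (2E)-4-bromo-3-methylbut-2-enoate | COC(=O)/C=C(\C)CBr | starting material
4 | lithium 3,3-dimethylhexa-1,5-dien-2-olate (lithium enolate of 2) | [Li]OC(=C)C(C)(C)CC=C | intermediate (not isolated)
5 | methyl (2E)-3,7,7-trimethyl-6-oxodeca-2,9-dienoate | COC(=O)/C=C(\C)CCC(=O)C(C)(C)CC=C | intermediate
6 | methyl (2E,6R)-6-hydroxy-3,7,7-trimethyldeca-2,9-dienoate | COC(=O)/C=C(\C)CC[C@@H](O)C(C)(C)CC=C | intermediate
7 | methyl (2E,6R)-6-(tert-butyldimethylsilyloxy)-3,7,7-trimethyldeca-2,9-dienoate | COC(=O)/C=C(\C)CC[C@@H](O[Si](C)(C)C(C)(C)C)C(C)(C)CC=C | intermediate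
8 | methyl (2E,6R,9E)-6-(tert-butyldimethylsilyloxy)-3,7,7-trimethyl-11-oxoundeca-2,9-dienoate | COC(=O)/C=C(\C)CC[C@@H](O[Si](C)(C)C(C)(C)C)C(C)(C)C/C=C/C=O | intermediate
9 | methyl (2E,6R,8E,10E)-6-(tert-butyldimethylsilyloxy)-3,7,7-trimethyl-11-(triethylsilyloxy)undeca-2,8,10-trienoate | COC(=O)/C=C(\C)CC[C@@H](O[Si](C)(C)C(C)(C)C)C(C)(C)/C=C/C=C/O[Si](CC)(CC)CC | intermediate
10 | (2E,6R,8E,10E)-6-(tert-butyldimethylsilyloxy)-3,7,7-trimethyl-11-(triethylsilyloxy)undeca-2,8,10-trien-1-ol | OC/C=C(\C)CC[C@@H](O[Si](C)(C)C(C)(C)C)C(C)(C)/C=C/C=C/O[Si](CC)(CC)CC | intermediate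
11 | (2E,6R,8E,10E)-6-(tert-butyldimethylsilyloxy)-3,7,7-trimethyl-11-(triethylsilyloxy)undeca-2,8,10-trienal | O=C/C=C(\C)CC[C@@H](O[Si](C)(C)C(C)(C)C)C(C)(C)/C=C/C=C/O[Si](CC)(CC)CC | intermediate (not isolated)
12 | Diels–Alder adduct: 3-(tert-butyldimethylsilyloxy)-8-(triethylsilyloxy)-4,4,10-trimethyl-trans-octal-6-ene-9-carbaldehyde (labdane numbering; 3R; C10 methyl, C9 formyl, C8 and C3 silyloxy groups on one face; H5, H8 and H9 on the other) | O=C[C@H]1[C@]2(C)CC[C@@H](O[Si](C)(C)C(C)(C)C)C(C)(C)[C@H]2C=C[C@H]1O[Si](CC)(CC)CC | intermediate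
13 | 3-(tert-butyldimethylsilyloxy)-8-(triethylsilyloxy)-4,4,10-trimethyl-trans-decalin-9-carbaldehyde (configuration as in 12) | O=C[C@H]1[C@]2(C)CC[C@@H](O[Si](C)(C)C(C)(C)C)C(C)(C)[C@H]2CC[C@H]1O[Si](CC)(CC)CC | intermediate
14 | 9-ethenyl-3-(tert-butyldimethylsilyloxy)-8-(triethylsilyloxy)-4,4,10-trimethyl-trans-decalin (configuration as in 12) | C=C[C@H]1[C@]2(C)CC[C@@H](O[Si](C)(C)C(C)(C)C)C(C)(C)[C@H]2CC[C@H]1O[Si](CC)(CC)CC | intermediate
15 | but-2-ynoic acid | CC#CC(=O)O | starting material
16 | 2-(trimethylsilyl)ethyl but-2-ynoate | CC#CC(=O)OCC[Si](C)(C)C | intermediate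
17 | 2-(trimethylsilyl)ethyl (2Z)-3-iodobut-2-enoate | C/C(I)=C/C(=O)OCC[Si](C)(C)C | intermediate
18 | B-alkyl-9-BBN: 9-[2-(decalin-9-yl)ethyl]-9-borabicyclo[3.3.1]nonane derived from 14 (boron on C12) | B4(CC[C@H]1[C@]2(C)CC[C@@H](O[Si](C)(C)C(C)(C)C)C(C)(C)[C@H]2CC[C@H]1O[Si](CC)(CC)CC)C5CCCC4CCC5 | intermediate (not isolated)
19 | 2-(trimethylsilyl)ethyl (13Z)-3-(tert-butyldimethylsilyloxy)-8-(triethylsilyloxy)-17-norlabd-13-en-15-oate | C/C(=C/C(=O)OCC[Si](C)(C)C)CC[C@H]1[C@]2(C)CC[C@@H](O[Si](C)(C)C(C)(C)C)C(C)(C)[C@H]2CC[C@H]1O[Si](CC)(CC)CC | intermediate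
20 | 2-(trimethylsilyl)ethyl (13Z)-3-(tert-butyldimethylsilyloxy)-8-hydroxy-17-norlabd-13-en-15-oate (8-OH axial, cis to the C10 methyl) | C/C(=C/C(=O)OCC[Si](C)(C)C)CC[C@H]1[C@]2(C)CC[C@@H](O[Si](C)(C)C(C)(C)C)C(C)(C)[C@H]2CC[C@H]1O | intermediate
21 | 2-(trimethylsilyl)ethyl (13Z)-3-(tert-butyldimethylsilyloxy)-8-oxo-17-norlabd-13-en-15-oate | C/C(=C/C(=O)OCC[Si](C)(C)C)CC[C@H]1[C@]2(C)CC[C@@H](O[Si](C)(C)C(C)(C)C)C(C)(C)[C@H]2CCC1=O | intermediate
22 | 2-(trimethylsilyl)ethyl (13Z)-3-(tert-butyldimethylsilyloxy)-8-hydroxy-17-(propan-2-ylidene)labd-13-en-15-oate (8-OH axial, cis to the C10 methyl; alkenyl group equatorial) | C/C(=C/C(=O)OCC[Si](C)(C)C)CC[C@H]1[C@]2(C)CC[C@@H](O[Si](C)(C)C(C)(C)C)C(C)(C)[C@H]2CC[C@]1(O)C=C(C)C | intermediate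
23 | (13Z)-3,8-dihydroxy-17-(propan-2-ylidene)labd-13-en-15-oic acid | C/C(=C/C(=O)O)CC[C@H]1[C@]2(C)CC[C@@H](O)C(C)(C)[C@H]2CC[C@]1(O)C=C(C)C | intermediate
24 | ozonide of 23: 5,5-dimethyl-1,2,4-trioxolan-3-yl group on C8 (mixture at the trioxolane CH) | C/C(=C/C(=O)O)CC[C@H]1[C@]2(C)CC[C@@H](O)C(C)(C)[C@H]2CC[C@]1(O)C3OOC(C)(C)O3 | intermediate (not isolated)
25 | CNP0273710.1: (13Z)-3,8-dihydroxy-17-oxolabd-13-en-15-oic acid, (3R,5S,8R,9S,10R); (2Z)-5-[(1S,2R,4aS,6R,8aR)-2-formyl-2,6-dihydroxy-5,5,8a-trimethyldecahydronaphthalen-1-yl]-3-methylpent-2-enoic acid | C/C(=C/C(=O)O)CC[C@H]1[C@]2(C)CC[C@@H](O)C(C)(C)[C@H]2CC[C@]1(O)C=O | target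

Total step count: 18. Longest linear sequence: 16 steps (steps 1–10 and 13–18).

**Steps most likely to fail**

1. Step 8 (key step). What may go wrong: loss of the silyl dienol ether or of the free enal in side reactions (hydrolysis on the oxidant, intramolecular vinylogous aldol or ene processes) before the congested C5–C10 bond forms, and leakage through the exo transition state to the cis ring fusion. Fallback (sets out from 9, returns at 13): the ring closure is run on the ester, so that no reduction or oxidation precedes it. Trienoate 9 is heated in o-xylene (170 °C, BHT, sealed tube), where the E-enoate should react through the same endo chair transition state to give the methyl ester adduct F1. Hydrogenation (H2, Pd/C, EtOAc) should give the saturated ester F2, reduction with iBu2AlH (CH2Cl2, −78 to 0 °C) the primary alcohol F3, and Dess–Martin oxidation aldehyde 13.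

2. Step 18. What may go wrong: loss of chemoselectivity, with ozone also attacking the conjugated Z-alkene of the side chain, or over-oxidation of the α-hydroxy aldehyde. Fallback (sets out from 21, returns at 25): the formyl carbon is introduced at the aldehyde oxidation level with no alkene to cleave. 2-Lithio-1,3-dithiane (THF, −78 to −20 °C, equatorial attack as in step 16) should give the dithianyl carbinol F4, Bu4NF (THF, 50 °C) the desilylated dithiane acid F5, and dithiane hydrolysis with I2/NaHCO3 in aqueous acetone at 0 °C compound 25.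

3. Step 16. What may go wrong: enolisation of the hindered ketone instead of addition, competing attack on the ester, or erosion of the equatorial facial preference. Fallback (sets out from 21, returns at 25): a small, weakly basic one-carbon nucleophile is used, and an alcohol oxidation replaces the alkene cleavage. Corey–Chaykovsky reaction with dimethylsulfonium methylide (Me3SI, KN(SiMe3)2, THF, −10 to 0 °C; equatorial attack forced by the axial C10 methyl) should give the spiro-epoxide F6 with the oxygen axial. Bu4NF (THF, 50 °C) should give the epoxy hydroxy acid F7, and hydroxide opening at the CH2 carbon (aq. NaOH, DMSO, 90 °C), which leaves C8 untouched, the triol acid F8. Primary-selective nitroxyl oxidation (TEMPO cat., N-chlorosuccinimide, Bu4NCl, CH2Cl2/aq. NaHCO3–K2CO3 buffer) should give 25.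

**Further compounds**

F1 | step 8 | methyl 3-(tert-butyldimethylsilyloxy)-8-(triethylsilyloxy)-4,4,10-trimethyl-trans-octal-6-ene-9-carboxylate (configuration as in 12) | COC(=O)[C@H]1[C@]2(C)CC[C@@H](O[Si](C)(C)C(C)(C)C)C(C)(C)[C@H]2C=C[C@H]1O[Si](CC)(CC)CC
F2 | step 8 | methyl 3-(tert-butyldimethylsilyloxy)-8-(triethylsilyloxy)-4,4,10-trimethyl-trans-decalin-9-carboxylate | COC(=O)[C@H]1[C@]2(C)CC[C@@H](O[Si](C)(C)C(C)(C)C)C(C)(C)[C@H]2CC[C@H]1O[Si](CC)(CC)CC
F3 | step 8 | [3-(tert-butyldimethylsilyloxy)-8-(triethylsilyloxy)-4,4,10-trimethyl-trans-decalin-9-yl]methanol | OC[C@H]1[C@]2(C)CC[C@@H](O[Si](C)(C)C(C)(C)C)C(C)(C)[C@H]2CC[C@H]1O[Si](CC)(CC)CC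
F4 | step 18 | 2-(trimethylsilyl)ethyl (13Z)-3-(tert-butyldimethylsilyloxy)-8-(1,3-dithian-2-yl)-8-hydroxy-17-norlabd-13-en-15-oate | C/C(=C/C(=O)OCC[Si](C)(C)C)CC[C@H]1[C@]2(C)CC[C@@H](O[Si](C)(C)C(C)(C)C)C(C)(C)[C@H]2CC[C@]1(O)C3SCCCS3
F5 | step 18 | (13Z)-8-(1,3-dithian-2-yl)-3,8-dihydroxy-17-norlabd-13-en-15-oic acid | C/C(=C/C(=O)O)CC[C@H]1[C@]2(C)CC[C@@H](O)C(C)(C)[C@H]2CC[C@]1(O)C3SCCCS3
F6 | step 16 | 2-(trimethylsilyl)ethyl (13Z)-3-(tert-butyldimethylsilyloxy)-8,17-epoxylabd-13-en-15-oate (epoxide oxygen axial, cis to the C10 methyl) | C/C(=C/C(=O)OCC[Si](C)(C)C)CC[C@H]1[C@]2(C)CC[C@@H](O[Si](C)(C)C(C)(C)C)C(C)(C)[C@H]2CC[C@]13CO3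
F7 | step 16 | (13Z)-8,17-epoxy-3-hydroxylabd-13-en-15-oic acid | C/C(=C/C(=O)O)CC[C@H]1[C@]2(C)CC[C@@H](O)C(C)(C)[C@H]2CC[C@]13CO3
F8 | step 16 | (13Z)-3,8,17-trihydroxylabd-13-en-15-oic acid | C/C(=C/C(=O)O)CC[C@H]1[C@]2(C)CC[C@@H](O)C(C)(C)[C@H]2CC[C@]1(O)CO
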